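## Analysis of the target

The target 18 is a flavone: a 4H-chromen-4-one (benzo ring A fused to pyranone ring C) with an aryl ring B on C2. It has no stereocentre and is flat, so the whole problem is where eight oxygen substituents go and which of them are methylated. Ring A is fully substituted (C5 OH, C6 OMe, C7 OH, C8 OMe), C3 carries a methoxyl, and ring B is a 4-hydroxy-2,5-dimethoxyphenyl group. The sensitive points are the three free phenols on electron-rich rings (easy oxidation), the O5 hydroxyl, which is hydrogen-bonded to the C4 carbonyl and alkylates slowly, and the pyranone ring, which hard nucleophiles open at C2. The difficulty is that five methyl ethers and three free hydroxyls must be told apart without any selective methylation or demethylation. A second difficulty is that an oxygen is hard to put on C3 of a finished flavone that has a 2'-substituted ring B. The strategy rests on one feature: the oxygens on C5, C7 and C8a of ring A alternate with C4a, C6 and C8, as in an acylphloroglucinol made from acetate units, and C4 (carbonyl), C3 (methoxyl) and C2 (oxygen) carry the same alternation on as a 2-methoxy-1,3-diketone. Rings A and C are therefore two folds of one linear poly-β-carbonyl chain, while the C6 and C8 methoxyls sit on the nucleophilic carbons of that phloroglucinol ring and can be added afterwards.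

## Retrosynthetic reasoning

**Target 18 to tris-benzyl ether 17.** The last disconnection cuts the three O–CH2Ph bonds on O5, O7 and O4'. One kind of protecting group then masks all three phenols through the basic and copper-mediated steps. A single hydrogenolysis frees them at the end and leaves the five methyl ethers and the C2=C3 bond alone.

**17 to dibromide 16, diphenol 15 and flavone 14.** The C6–OMe and C8–OMe bonds are cut next, because these two oxygens are the only ones on rings A and C that lie off the acetate pattern. C6 and C8 are the carbons between the oxygens of a phloroglucinol-type ring and are the most nucleophilic positions of 14. Each C–O bond is therefore traced back to a C–Br bond (16) and then, by way of the free diphenol 15, to C–H (14). Both positions are to be substituted, so no choice between them has to be made. The forward sequence must brominate ring A and not ring B, cap O5 and O7 before the copper-mediated displacement, and exchange both bromides for methoxyl.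

**14 to pyranone 11 (the key disconnection).** Ring C is opened at O1–C2 by formal hydration, which gives the 2,4,6-trihydroxyaryl 2-methoxy-1,3-diketone 13. Ring A is opened at C4a–C8a in the retro-Claisen sense, which gives the linear tetraoxo ester 12, and the first three acetate units of 12 are stored as the 4-hydroxy-2-pyranone 11. The cut is made here and not at C4a–C4 or C2–C1', which would mean acylating a preformed phloroglucinol. One chain then delivers both rings with every carbon at the right oxidation level and with the C3 methoxyl already in place. Storing chain carbons 1 to 5 in the pyranone keeps the polycarbonyl compound from folding before it is asked to. The forward step has to open the lactone, fold the chain by Claisen and not by aldol condensation, and then close O1–C2 with loss of the elements of water.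

**11 to pyranone ketone 10 and ester 7.** The bond between the methoxy-bearing carbon and the aroyl carbon is cut. It separates ring B, at the oxidation level of a benzoate, from the aliphatic chain. In the forward sense the last-formed, most nucleophilic carbanion of a polyanion of 10 meets an ester that has no α-hydrogen and cannot condense with itself. The forward reaction has to acylate at the terminal carbon only and must tolerate a product that is more acidic than the starting ketone.

**10 to 8 and 9.** The bond between the side-chain methylene and the ketone carbon is cut. The dianion of 8 is acylated at its methyl carbon by ester 9, which brings in the future C3 together with its methoxyl. Both pieces are bulk chemicals.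

**7 back to 1.** Ester 7 is taken back to aldehyde 6 (a change of oxidation level). 6 goes back to ether 4 by removal of the formyl carbon para to the benzyloxy group, 4 to phenol 3 by the O–benzyl bond, and 3 to aldehyde 1, whose formyl group is traded for the hydroxyl by way of formate 2. In the forward direction the aldehyde carbon of 1 is lost and a new one is introduced para to the new oxygen. The gain is that a cheap 2,5-dioxygenated benzene receives its third oxygen and its carboxyl carbon with positional control from the substituents already present.

## Alternatives that were turned down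

**Alternative 1:** Ring C is cut at O1–C8a and at C4a–C4. Ring A then arrives as an aryne released from the silylaryl triflate A2, and C4, C3, C2 and ring B arrive as the arylpropiolic acid A3.
- Forward key step: a fluoride source frees the aryne, the carboxylate oxygen of A3 adds to it, the aryl anion attacks the acyl carbon, and the resulting o-hydroxyaryl ynone closes O1–C2 by conjugate addition to give flavone A1.
- For it: it is convergent and makes two bonds and a ring in one flask. The alkoxy group next to the aryne bond sends the oxygen to the distal carbon, which is the regiochemistry needed. A1 already carries the C6 methoxyl.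
- Against it: A1 has hydrogen at C3 and at C8, so two oxygens must still be added to the finished flavone. One needs oxidation at C3 beside a 2'-methoxyaryl group. The other needs halogenation and methoxylation at C8 of a ring whose oxygens are all etherified, which competes poorly with the trialkoxy ring B. A2 carries three contiguous alkoxy groups, a silyl group and a triflate and needs a long preparation of its own. The isopropyl ethers of A1 need a Lewis acid for removal, which puts the methyl ethers next to the carbonyl at risk.
- Comparison: alternative 1 is stronger in convergency and in bonds formed per step. The chosen route takes the C3 methoxyl from a bulk ester and adds the C6 and C8 oxygens in one double operation on the most reactive ring, where alternative 1 needs two unlike late oxidations.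

**Alternative 2:** Ring C is cut at C4a–C4, C4–C3 and O1–C2 and is assembled from three components: the iodoresorcinol A5, carbon monoxide A7 and the arylalkyne A6.
- Forward key step: A5 adds oxidatively to zerovalent palladium, A7 inserts to give an aroylpalladium species, coupling with A6 gives an o-hydroxyaryl ynone, and in a secondary amine this closes in the 6-endo mode to flavone A4.
- For it: it is the most convergent plan of all. Ring A enters with all four oxygens in place and differentiated, and A5 is symmetric, so either hydroxyl gives A4. On ring A it is clearly stronger than the chosen route, which needs three steps for the C6 and C8 methoxyls.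
- Against it: A4 has hydrogen at C3, so the C3 oxygen must be added late and methylated in the presence of the free O5 hydroxyl. A5 is a hexasubstituted, very electron-rich iodoarene flanked by two hydroxyls. Slow oxidative addition, loss of iodine, direct coupling without uptake of A7 and 5-exo closure to an aurone are all open to it. A5 is also not a short preparation.
- Comparison: the chosen route gives up the ready-made ring A. In return the C3 methoxyl is built in from the start and the carbon skeleton comes from three cheap compounds, with the oxygens at C6 and C8 added by known flavone chemistry.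

**Alternative 3:** Ring A is cut at C4a–C5 and built from a squarate. The pyranone A11 (ring C with ring B attached) would be metalated at C6 and added to the squaric ester A10, and O-methylation would give the 4-methoxycyclobutenone A9.
- Forward key step: heating A9 in an aromatic solvent opens the four-membered ring to a dienylketene. Its ketene carbon bonds to C5 of the pyranone by 6π electrocyclisation, and tautomerisation gives flavone A8.
- For it: ring A is formed fully substituted in one reagent-free pericyclic cascade with fixed regiochemistry, and A8 already holds the C3 and C8 methoxyls. On completeness of ring A in the key step it is stronger than the chosen route.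
- Against it: A8 carries the same isopropyl ether on O6 and on O7, but the target needs methyl on O6 and hydrogen on O7. After dealkylation the 5,6,7-triol would have to be methylated at the central O6 only, and the more acidic O7 would react first. A differently substituted squaric ester would move the problem to the regiochemistry of the addition. A metalated 4-pyranone such as that from A11 is a base-sensitive nucleophile, and A11 needs its own synthesis.
- Comparison: in the chosen route O7 and O6 are distinguished by origin. O7 comes from the chain as a phenol and O6 enters as methoxide, so the selective methylation never arises.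

Key step: step 7

Remark on the chemistry: 11, 12 and 13 are drawn as keto tautomers. Each is racemic at the methoxy-bearing carbon and enolises freely, which has no consequence because that carbon becomes the sp2 carbon C3 of the flavone.

## Route

Step 1
Reactants: 1 2,5-dimethoxybenzaldehyde
Product: 3 2,5-dimethoxyphenol, via 2,5-dimethoxyphenyl formate 2 (not isolated)
Conditions: H2O2 (30% aq., 1.3 equiv), H2SO4 (cat.), MeOH, rt
Reagents that add atoms: hydrogen peroxide, OO
Why: Acid-catalysed Dakin-type (Baeyer–Villiger) oxidation; the electron-rich aryl group with its ortho methoxyl migrates to oxygen in preference to hydride, and formate 2 is methanolysed in the same flask.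

Step 2
Reactants: 3 2,5-dimethoxyphenol
Product: 4 2-(benzyloxy)-1,4-dimethoxybenzene
Conditions: BnBr (1.1 equiv), K2CO3, DMF, 60 °C
Reagents that add atoms: benzyl bromide, BrCc1ccccc1
Why: Williamson ether synthesis on an unhindered phenoxide.

Step 3
Reactants: 4 2-(benzyloxy)-1,4-dimethoxybenzene
Product: 6 4-(benzyloxy)-2,5-dimethoxybenzaldehyde, via Vilsmeier iminium chloride 5 (not isolated)
Conditions: POCl3, DMF, 0 → 70 °C; then ice–water
Reagents that add atoms: N,N-dimethylformamide, CN(C)C=O; water, O
Why: Vilsmeier–Haack formylation; C5 of 4 is para to the benzyloxy group and ortho to a methoxyl, whereas C3 is wedged between two alkoxy groups and C6 has only one ortho donor, the same preference that turns 1,2,4-trialkoxybenzenes into 2,4,5-trialkoxybenzaldehydes.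

Step 4
Reactants: 6 4-(benzyloxy)-2,5-dimethoxybenzaldehyde
Product: 7 methyl 4-(benzyloxy)-2,5-dimethoxybenzoate
Conditions: I2 (1.3 equiv), KOH (2.6 equiv), MeOH, 0 °C
Reagents that add atoms: methanol, CO
Why: Oxidative esterification; the methyl hemiacetal of the aldehyde is oxidised by hypoiodite, and the ring, deactivated by the formyl group, should not be iodinated in basic methanol.

Step 5
Reactants: 8 4-hydroxy-6-methyl-2H-pyran-2-one (triacetic acid lactone); 9 methyl methoxyacetate
Product: 10 4-hydroxy-6-(3-methoxy-2-oxopropyl)-2H-pyran-2-one
Conditions: 8 (2.1 equiv), LiN(iPr)2 (4.3 equiv), THF, −78 → 0 °C; 9 (1.0 equiv), −78 °C → rt; then 1 M HCl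
Reagents that add atoms: none
Why: Claisen-type acylation of the dianion of 8 at its methyl carbon, the last-formed and most nucleophilic site; the second equivalent of dianion takes up the proton of the more acidic product, so that no free amide base is left to enolise ester 9, and unreacted 8 should be recoverable.

Step 6
Reactants: 10 4-hydroxy-6-(3-methoxy-2-oxopropyl)-2H-pyran-2-one; 7 methyl 4-(benzyloxy)-2,5-dimethoxybenzoate
Product: 11 6-{4-[4-(benzyloxy)-2,5-dimethoxyphenyl]-3-methoxy-2,4-dioxobutyl}-4-hydroxy-2H-pyran-2-one (racemic)
Conditions: LiN(iPr)2 (4.2 equiv), THF, −78 → −10 °C; 7 (1.0 equiv), −78 → 0 °C; then cold 1 M HCl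
Reagents that add atoms: none
Why: Terminal acylation of a β-polycarbonyl polyanion (Claisen condensation): the third deprotonation of 10 can only take place at the methoxy-bearing methylene, and this last-formed carbanion is the one that adds to the ester. Ester 7 has no α-hydrogen and so acts only as acceptor, and the fourth equivalent of base holds the acidic 2-methoxy-1,3-diketone as its enolate until the quench.

Step 7
Reactants: 11 6-{4-[4-(benzyloxy)-2,5-dimethoxyphenyl]-3-methoxy-2,4-dioxobutyl}-4-hydroxy-2H-pyran-2-one
Product: 14 2-[4-(benzyloxy)-2,5-dimethoxyphenyl]-5,7-dihydroxy-3-methoxy-4H-chromen-4-one, via open-chain tetraoxo ester 12 (not isolated), via acylphloroglucinol diketone 13 (not isolated)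
Conditions: Mg(OMe)2 (8 equiv), MeOH, reflux; then HCl (aq.) to pH 1, MeOH, 60 °C
Reagents that add atoms: none
Why: Mg(OMe)2 adds to the lactone carbonyl of 11 and opens the pyranone to the magnesium chelate of the methyl 3,5,7,9-tetraoxo ester 12 (chain numbered from the ester carbon); the carbanion at chain C6 (future C4a), held between two chelated ketones, attacks the ester carbon (future C8a) in a 6-exo-trig Claisen closure, methoxide leaves, and the cyclohexanetrione enolises irreversibly to the 2,4,6-trihydroxyaryl diketone 13. On acidification an ortho hydroxyl of 13 adds to the aroyl carbonyl in a 6-exo-trig closure and the hemiketal loses water across C2–C3, which closes ring C. The closest known reaction type is the magnesium-alkoxide-mediated Claisen cyclisation of 6-(2-oxoalkyl)-4-hydroxy-2-pyranones and 3,5,7-triketo esters to acylphloroglucinols, followed by the acid cyclodehydration of o-hydroxyaryl 1,3-diketones that ends a Baker–Venkataraman flavone synthesis. No stereocentre is formed, and the racemic methoxy-bearing carbon of 11 becomes the sp2 carbon C3. The step needs the Claisen fold to win over two aldol folds, attack of chain C2 on the C7 ketone (a resorcylate) and attack of pyranone C5 on the aroyl carbonyl before ring opening (a 5-aryl-4,7-dihydroxycoumarin). Chelation by magnesium turns the ketone carbonyls into enolates that no longer accept nucleophiles while the ester carbonyl stays electrophilic, and the aroyl carbonyl is further shielded by its ortho methoxyl and its methoxy-bearing neighbour. The same chelate protects the 2-methoxy-1,3-diketone from retro-Claisen cleavage by methoxide. The closure of ring C raises no regiochemical question because the two ortho hydroxyls of 13 are equivalent.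

Step 8
Reactants: 14 2-[4-(benzyloxy)-2,5-dimethoxyphenyl]-5,7-dihydroxy-3-methoxy-4H-chromen-4-one
Product: 15 2-[4-(benzyloxy)-2,5-dimethoxyphenyl]-6,8-dibromo-5,7-dihydroxy-3-methoxy-4H-chromen-4-one
Conditions: NBS (2.05 equiv), DMF, 0 °C → rt, dark
Reagents that add atoms: N-bromosuccinimide, O=C1CCC(=O)N1Br
Why: Electrophilic aromatic bromination; C6 and C8 each lie ortho or para to two free hydroxyls of a phloroglucinol-type ring and should react far faster than ring B, which has only ether donors and is attached to the electron-poor C2 of the chromone.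

Step 9
Reactants: 15 2-[4-(benzyloxy)-2,5-dimethoxyphenyl]-6,8-dibromo-5,7-dihydroxy-3-methoxy-4H-chromen-4-one
Product: 16 5,7-bis(benzyloxy)-2-[4-(benzyloxy)-2,5-dimethoxyphenyl]-6,8-dibromo-3-methoxy-4H-chromen-4-one
Conditions: BnBr (3 equiv), K2CO3, KI (cat.), DMF, 70 °C
Reagents that add atoms: benzyl bromide, BrCc1ccccc1
Why: Williamson etherification; O7 reacts first, the chelated O5 needs the heat and the iodide catalysis, and C-alkylation is excluded because C6 and C8 are blocked.

Step 10
Reactants: 16 5,7-bis(benzyloxy)-2-[4-(benzyloxy)-2,5-dimethoxyphenyl]-6,8-dibromo-3-methoxy-4H-chromen-4-one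
Product: 17 5,7-bis(benzyloxy)-2-[4-(benzyloxy)-2,5-dimethoxyphenyl]-3,6,8-trimethoxy-4H-chromen-4-one
Conditions: NaOMe (10 equiv), CuBr (0.4 equiv), DMF–MeOH, 110 °C; then dilute HCl
Reagents that add atoms: sodium methoxide, [Na+].[O-]C
Why: Ullmann-type copper-catalysed methoxylation of aryl bromides, the known way from 6,8-dibromo-5,7-dialkoxyflavones to 5,6,7,8-tetraoxygenated flavones. No free phenol is left to slow the exchange, and any opening of the pyranone by methoxide at C2 is reversed on acidic work-up.

Step 11
Reactants: 17 5,7-bis(benzyloxy)-2-[4-(benzyloxy)-2,5-dimethoxyphenyl]-3,6,8-trimethoxy-4H-chromen-4-one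
Product: 18 5,7-dihydroxy-2-(4-hydroxy-2,5-dimethoxyphenyl)-3,6,8-trimethoxy-4H-chromen-4-one (5,7,4'-trihydroxy-3,6,8,2',5'-pentamethoxyflavone)
Conditions: H2 (1 atm), Pd/C (10%), EtOAc–MeOH, rt
Reagents that add atoms: none
Why: Hydrogenolysis of three benzyl aryl ethers; aryl methyl ethers and the C2=C3 bond of the chromone are inert under these conditions.

## Compound list

1 | 2,5-dimethoxybenzaldehyde | COc1ccc(OC)c(C=O)c1 | starting material
2 | 2,5-dimethoxyphenyl formate | COc1ccc(OC)c(OC=O)c1 | intermediate (not isolated)
3 | 2,5-dimethoxyphenol | COc1ccc(OC)c(O)c1 | intermediate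
4 | 2-(benzyloxy)-1,4-dimethoxybenzene | COc1ccc(OC)c(OCc2ccccc2)c1 | intermediate
5 | N-{[4-(benzyloxy)-2,5-dimethoxyphenyl]methylidene}-N-methylmethanaminium chloride | COc1cc(C=[N+](C)C)c(OC)cc1OCc1ccccc1.[Cl-] | intermediate (not isolated)
6 | 4-(benzyloxy)-2,5-dimethoxybenzaldehyde | COc1cc(C=O)c(OC)cc1OCc1ccccc1 | intermediate
7 | methyl 4-(benzyloxy)-2,5-dimethoxybenzoate | COC(=O)c1cc(OC)c(OCc2ccccc2)cc1OC | intermediate
8 | 4-hydroxy-6-methyl-2H-pyran-2-one (triacetic acid lactone) | Cc1cc(O)cc(=O)o1 | starting material
9 | methyl methoxyacetate | COCC(=O)OC | starting material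
10 | 4-hydroxy-6-(3-methoxy-2-oxopropyl)-2H-pyran-2-one | COCC(=O)Cc1cc(O)cc(=O)o1 | intermediate
11 | 6-{4-[4-(benzyloxy)-2,5-dimethoxyphenyl]-3-methoxy-2,4-dioxobutyl}-4-hydroxy-2H-pyran-2-one (racemic) | O=c1cc(O)cc(CC(=O)C(OC)C(=O)c2cc(OC)c(OCc3ccccc3)cc2OC)o1 | intermediate
12 | methyl 9-[4-(benzyloxy)-2,5-dimethoxyphenyl]-8-methoxy-3,5,7,9-tetraoxononanoate (racemic) | COC(=O)CC(=O)CC(=O)CC(=O)C(OC)C(=O)c1cc(OC)c(OCc2ccccc2)cc1OC | intermediate (not isolated)
13 | 1-[4-(benzyloxy)-2,5-dimethoxyphenyl]-2-methoxy-3-(2,4,6-trihydroxyphenyl)propane-1,3-dione (racemic) | COC(C(=O)c1c(O)cc(O)cc1O)C(=O)c1cc(OC)c(OCc2ccccc2)cc1OC | intermediate (not isolated)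
14 | 2-[4-(benzyloxy)-2,5-dimethoxyphenyl]-5,7-dihydroxy-3-methoxy-4H-chromen-4-one | COc1cc(-c2oc3cc(O)cc(O)c3c(=O)c2OC)c(OC)cc1OCc1ccccc1 | intermediate
15 | 2-[4-(benzyloxy)-2,5-dimethoxyphenyl]-6,8-dibromo-5,7-dihydroxy-3-methoxy-4H-chromen-4-one | COc1cc(-c2oc3c(Br)c(O)c(Br)c(O)c3c(=O)c2OC)c(OC)cc1OCc1ccccc1 | intermediate
16 | 5,7-bis(benzyloxy)-2-[4-(benzyloxy)-2,5-dimethoxyphenyl]-6,8-dibromo-3-methoxy-4H-chromen-4-one | COc1cc(-c2oc3c(Br)c(OCc4ccccc4)c(Br)c(OCc4ccccc4)c3c(=O)c2OC)c(OC)cc1OCc1ccccc1 | intermediate
17 | 5,7-bis(benzyloxy)-2-[4-(benzyloxy)-2,5-dimethoxyphenyl]-3,6,8-trimethoxy-4H-chromen-4-one | COc1cc(-c2oc3c(OC)c(OCc4ccccc4)c(OC)c(OCc4ccccc4)c3c(=O)c2OC)c(OC)cc1OCc1ccccc1 | intermediate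
18 | 5,7-dihydroxy-2-(4-hydroxy-2,5-dimethoxyphenyl)-3,6,8-trimethoxy-4H-chromen-4-one | COc1cc(-c2oc3c(OC)c(O)c(OC)c(O)c3c(=O)c2OC)c(OC)cc1O | target

## Step count and least certain steps

Total: 11 steps. Longest linear sequence: 10 steps (steps 1 to 4 and 6 to 11, from 1 to 18). The branch from 8 and 9 joins at step 6.

**Step 7 (key step).** The chain may fold by aldol instead of Claisen condensation. The pyranone anion may also resist methanolysis, or methoxide may cleave the aroyl group from the 2-methoxy-1,3-diketone by retro-Claisen reaction before ring A is closed. All three follow from the many nearly equal acidic and electrophilic sites of a tetracarbonyl chain.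
Fallback, from 7, back at 14: the fold is given up and ring C is built on a preformed phloroglucinol ring. Ester 7 is saponified (LiOH, THF–H2O) to 4-(benzyloxy)-2,5-dimethoxybenzoic acid F1. F1 is dehydrated with N,N'-dicyclohexylcarbodiimide to 4-(benzyloxy)-2,5-dimethoxybenzoic anhydride F2. F2 is heated with purchased 2-methoxy-1-(2,4,6-trihydroxyphenyl)ethan-1-one F3 and triethylamine at about 160 °C (Allan–Robinson condensation). The aroyl esters on the crude product are then cleaved with KOH in aqueous methanol, which should give 14.

**Step 6.** Addition of the trianion to the electron-rich, ortho-substituted ester may be slow, so that proton transfer from product to trianion and poor solubility of the lithium polyanion stop the reaction early.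
Fallback, from 10 and 6, back at 11: the same trianion of 10 is added to aldehyde 6, a much better electrophile whose adduct does not quench the base. This aldol addition should give 6-{4-[4-(benzyloxy)-2,5-dimethoxyphenyl]-4-hydroxy-3-methoxy-2-oxobutyl}-4-hydroxy-2H-pyran-2-one F4 as a mixture of racemic diastereomers. Oxidation of its benzylic alcohol with Dess–Martin periodinane in CH2Cl2 leads to 11.

**Step 10.** Each bromide sits between two alkoxy groups, so the exchange may stop after one substitution or be overtaken by reductive loss of bromine. Long heating with methoxide may also degrade the pyranone.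
Fallback, from 16, back at 17: the carbon–oxygen bonds are made by way of boron. Miyaura borylation of 16 (B2pin2, PdCl2(dppf), KOAc, dioxane, 90 °C) should give 5,7-bis(benzyloxy)-2-[4-(benzyloxy)-2,5-dimethoxyphenyl]-3-methoxy-6,8-bis(4,4,5,5-tetramethyl-1,3,2-dioxaborolan-2-yl)-4H-chromen-4-one F5. Oxidation (H2O2, aq. NaHCO3, THF) gives 5,7-bis(benzyloxy)-2-[4-(benzyloxy)-2,5-dimethoxyphenyl]-6,8-dihydroxy-3-methoxy-4H-chromen-4-one F6. Methylation (MeI, K2CO3, acetone) gives 17.

**Step 9.** Alkylation of O5 may stay incomplete, because this hydroxyl is hydrogen-bonded to the C4 carbonyl and flanked by bromine.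
Fallback, from 15, back at 18: O5 is given a smaller group that is removed by chelation control.
- Benzylation of the free O7 alone (BnBr, 1.1 equiv, K2CO3, acetone, rt) gives 7-(benzyloxy)-2-[4-(benzyloxy)-2,5-dimethoxyphenyl]-6,8-dibromo-5-hydroxy-3-methoxy-4H-chromen-4-one F7.
- Methylation of O5 (MeI, K2CO3, DMF, 60 °C) gives 7-(benzyloxy)-2-[4-(benzyloxy)-2,5-dimethoxyphenyl]-6,8-dibromo-3,5-dimethoxy-4H-chromen-4-one F8.
- The conditions of step 10 give 7-(benzyloxy)-2-[4-(benzyloxy)-2,5-dimethoxyphenyl]-3,5,6,8-tetramethoxy-4H-chromen-4-one F9.
- BCl3 in CH2Cl2 (−78 → 0 °C) cleaves the 5-methyl ether, which is activated by six-membered chelation to the C4 carbonyl, together with both benzyl ethers, and should give 18. Temperature and reagent amount must be controlled so that the C3 and C6 methyl ethers stay.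

## Further compounds

F1 | step 7 | 4-(benzyloxy)-2,5-dimethoxybenzoic acid | COc1cc(C(=O)O)c(OC)cc1OCc1ccccc1
F2 | step 7 | 4-(benzyloxy)-2,5-dimethoxybenzoic anhydride | COc1cc(C(=O)OC(=O)c2cc(OC)c(OCc3ccccc3)cc2OC)c(OC)cc1OCc1ccccc1
F3 | step 7 | 2-methoxy-1-(2,4,6-trihydroxyphenyl)ethan-1-one | COCC(=O)c1c(O)cc(O)cc1O
F4 | step 6 | 6-{4-[4-(benzyloxy)-2,5-dimethoxyphenyl]-4-hydroxy-3-methoxy-2-oxobutyl}-4-hydroxy-2H-pyran-2-one (mixture of racemic diastereomers) | O=c1cc(O)cc(CC(=O)C(OC)C(O)c2cc(OC)c(OCc3ccccc3)cc2OC)o1
F5 | step 10 | 5,7-bis(benzyloxy)-2-[4-(benzyloxy)-2,5-dimethoxyphenyl]-3-methoxy-6,8-bis(4,4,5,5-tetramethyl-1,3,2-dioxaborolan-2-yl)-4H-chromen-4-one | COc1cc(-c2oc3c(B4OC(C)(C)C(C)(C)O4)c(OCc4ccccc4)c(B4OC(C)(C)C(C)(C)O4)c(OCc4ccccc4)c3c(=O)c2OC)c(OC)cc1OCc1ccccc1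
F6 | step 10 | 5,7-bis(benzyloxy)-2-[4-(benzyloxy)-2,5-dimethoxyphenyl]-6,8-dihydroxy-3-methoxy-4H-chromen-4-one | COc1cc(-c2oc3c(O)c(OCc4ccccc4)c(O)c(OCc4ccccc4)c3c(=O)c2OC)c(OC)cc1OCc1ccccc1
F7 | step 9 | 7-(benzyloxy)-2-[4-(benzyloxy)-2,5-dimethoxyphenyl]-6,8-dibromo-5-hydroxy-3-methoxy-4H-chromen-4-one | COc1cc(-c2oc3c(Br)c(OCc4ccccc4)c(Br)c(O)c3c(=O)c2OC)c(OC)cc1OCc1ccccc1
F8 | step 9 | 7-(benzyloxy)-2-[4-(benzyloxy)-2,5-dimethoxyphenyl]-6,8-dibromo-3,5-dimethoxy-4H-chromen-4-one | COc1cc(-c2oc3c(Br)c(OCc4ccccc4)c(Br)c(OC)c3c(=O)c2OC)c(OC)cc1OCc1ccccc1
F9 | step 9 | 7-(benzyloxy)-2-[4-(benzyloxy)-2,5-dimethoxyphenyl]-3,5,6,8-tetramethoxy-4H-chromen-4-one | COc1cc(-c2oc3c(OC)c(OCc4ccccc4)c(OC)c(OC)c3c(=O)c2OC)c(OC)cc1OCc1ccccc1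
A1 | alternative 1 | 2-[4-(benzyloxy)-2,5-dimethoxyphenyl]-6-methoxy-5,7-di(propan-2-yloxy)-4H-chromen-4-one | COc1cc(-c2cc(=O)c3c(OC(C)C)c(OC)c(OC(C)C)cc3o2)c(OC)cc1OCc1ccccc1
A2 | alternative 1 | 4-methoxy-3,5-di(propan-2-yloxy)-2-(trimethylsilyl)phenyl trifluoromethanesulfonate | COc1c(OC(C)C)cc(OS(=O)(=O)C(F)(F)F)c([Si](C)(C)C)c1OC(C)C
A3 | alternative 1 | 3-[4-(benzyloxy)-2,5-dimethoxyphenyl]prop-2-ynoic acid | COc1cc(C#CC(=O)O)c(OC)cc1OCc1ccccc1
A4 | alternative 2 | 7-(benzyloxy)-2-[4-(benzyloxy)-2,5-dimethoxyphenyl]-5-hydroxy-6,8-dimethoxy-4H-chromen-4-one | COc1cc(-c2cc(=O)c3c(O)c(OC)c(OCc4ccccc4)c(OC)c3o2)c(OC)cc1OCc1ccccc1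
A5 | alternative 2 | 5-(benzyloxy)-2-iodo-4,6-dimethoxybenzene-1,3-diol | COc1c(O)c(I)c(O)c(OC)c1OCc1ccccc1
A6 | alternative 2 | 1-(benzyloxy)-4-ethynyl-2,5-dimethoxybenzene | COc1cc(C#C)c(OC)cc1OCc1ccccc1
A7 | alternative 2 | carbon monoxide | [C-]#[O+]
A8 | alternative 3 | 2-[4-(benzyloxy)-2,5-dimethoxyphenyl]-5-hydroxy-3,8-dimethoxy-6,7-di(propan-2-yloxy)-4H-chromen-4-one | COc1cc(-c2oc3c(OC)c(OC(C)C)c(OC(C)C)c(O)c3c(=O)c2OC)c(OC)cc1OCc1ccccc1
A9 | alternative 3 | 4-{6-[4-(benzyloxy)-2,5-dimethoxyphenyl]-5-methoxy-4-oxo-4H-pyran-2-yl}-4-methoxy-2,3-di(propan-2-yloxy)cyclobut-2-en-1-one (racemic) | COC1(c2cc(=O)c(OC)c(-c3cc(OC)c(OCc4ccccc4)cc3OC)o2)C(=O)C(OC(C)C)=C1OC(C)C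
A10 | alternative 3 | 3,4-di(propan-2-yloxy)cyclobut-3-ene-1,2-dione | CC(C)OC1=C(OC(C)C)C(=O)C1=O
A11 | alternative 3 | 2-[4-(benzyloxy)-2,5-dimethoxyphenyl]-3-methoxy-4H-pyran-4-one | COc1cc(-c2occc(=O)c2OC)c(OC)cc1OCc1ccccc1
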